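Ring grows from the meeting of substrate and activator, so I asked of each flask how long the two had shared it.

| flask | substrate | activator | remark | time |
|---|---|---|---|---|
| teal | 0.18 M | 0.18 M | run made earlier |  |
| blue | 0.36 M | 0.18 M | run made earlier |  |
| gamma | 0.18 M (fed, over 1.0 h) | 0.180 M | all else is in the flask from the start; the feed brings no volume worth counting | 80 min |
| zeta | 0.18 M | 0.180 M (fed, over 1.0 h) | all else is in the flask from the start; the feed brings no volume worth counting | 80 min |
| eta | 0.18 M | 0.180 M | everything together at the start | 80 min |

| run | time / min | ring / % |
|---|---|---|
| teal | 6.00 | 6 |
| teal | 10.0 | 5 |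
| teal | 20.0 | 17 |
| teal | 30.0 | 22 |
| teal | 50.0 | 31 |
| teal | 80.0 | 40 |
| blue | 0.500 | 0 |
| blue | 1.50 | 0 |
| blue | 3.00 | 0 |
| blue | 4.00 | 0 |
| blue | 6.00 | 4 |
| blue | 8.00 | 3 |

(each reading ± 1.5 percentage points)

- in percentages every species weighs as the substrate in it: one open dimer counts as two
- steps that have been proposed: substrate + activator -> activated form; activated form -> ring; substrate + activated form -> open dimer; 2 activator -> self-condensation product; activator -> decomposed reagent

- the flask that comes out highest in amount of ring, in percent of the substrate charged, or "all alike" when all lie within 1.5 percentage points (gamma / zeta / eta / all alike)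
- ring at the end, in percent of the substrate charged, gamma
- ring at the end, in percent of the substrate charged, zeta
- ring at the end, in percent of the substrate charged, eta

The teal run, with equal charges, is the symmetric case: for a second-order meeting, ring over what is not yet ring grows evenly in time. I read that growth from its last reading, 40 % at 80.0 min:

growth = ring share / (one minus ring share) / time = 0.00833 min⁻¹

contact time = time − feed time / 2 = 50.0 min

contact number = growth × contact time = 0.417

ring share = contact number / (one plus contact number)

This contact number is the growth multiplied by the mean time the fed partner spends in the flask. At one extreme, the whole charge goes in at the start, which gives 0.667 and ring 40.0 %. At the other, it is tipped in as the feed ends, which gives 0.167 and ring 14.3 %. Each portion of a steady feed arrives between those moments, so the contact time of 50.0 min is shorter than 80 min and longer than 20.0 min. I therefore expected 29.4 % for gamma and for zeta alike, and eta highest.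

The forecast also put eta highest, at 40 %, but it separated the fed flasks: gamma 31 %, zeta 27 %. Its ground for the split was selectivity: “Gamma keeps substrate low, so selectivity is better”, while zeta, keeping substrate high, was to form more dimer.

    substrate + activator → activated form (k = 0.0984 L mol⁻¹ min⁻¹)
    activated form → ring (k = 0.132 min⁻¹)
    substrate + activated form → open dimer (k = 0.113 L mol⁻¹ min⁻¹)
    2 activator → self-condensation product (k = 0.0318 L mol⁻¹ min⁻¹)
    activator → decomposed reagent (k = 0.00371 min⁻¹)

Eta gave 39.7 %. For the two fed flasks the contact number 0.417 had promised 29.4 %, which is less than zeta's 32.2 % and more than gamma's 25.2 %. Over gamma's first hour activator averaged 0.113 M, and self-condensation product reached 0.0266 M by 60.0 min; over zeta's first hour activator averaged 0.0595 M, and the product reached 0.00820 M. Eta's neighbour with 0.11 M of substrate keeps eta's activator and time, so its number is 0.667, which places its ring between the equal-charge 40.0 % and the pseudo-first-order 48.7 %; it gave 45.7 %.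

The numbers in the tables stem from a simulated flask on assumed constants; scatter was added.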